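We must decide at 2.0 h whether to touch the zeta flask or leave it, so we count the half-lives its links still face.

| setting | zeta | delta | flask |
|---|---|---|---|
| first end groups | 2 M | 2 M | 2.0 M |
| second end groups | 1.9 M | 1.9 M | 1.90 M |
| protic impurity | 0.10 M | 0.10 M | 0.100 M |
| temperature | 60 °C | 55 °C | 60 °C |
| remark | the very flask that is asked about, followed so far | run made earlier |  |
| time |  |  | 2.0 h |

| run | time / min | links / % |
|---|---|---|
| zeta | 20.0 | 48 |
| zeta | 40.0 | 43 |
| zeta | 60.0 | 40 |
| zeta | 80.0 | 42 |
| zeta | 90.0 | 36 |
| zeta | 120 | 35 |
| delta | 20.0 | 52 |
| delta | 40.0 | 49 |
| delta | 60.0 | 42 |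
| delta | 80.0 | 49 |
| delta | 90.0 | 44 |
| delta | 120 | 42 |

(each reading ± 2 percentage points)

- Friday's: change nothing and wait 4.0 h more
- Tuesday's: at 2.0 h raise the temperature by 10 K, then wait 4.0 h
- Monday's: at 2.0 h take out 90% of the by-product then present, then wait 4.0 h

- additions leave the volume as it is

* links, in percent of the first end groups first charged, at 2.0 h
* the option that brings most further links ("none" if no option brings more than 2 percentage points) (Friday's / Tuesday's / Monday's / none)
* links present, in percent of the first end groups first charged, after Friday's
* links present, in percent of the first end groups first charged, after Monday's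

What do the runs show? In zeta, links go from 48% at 20.0 min to 35% at 120 min. In delta, the cooler run, they go from 52% to 42%.

What do you carry forward? Zeta's first and last readings give 219 min. This is the link half-life, the time in which c(links) shrinks by a factor of two, taken as an apparent first-order loss.

Is that firm? No. Each reading is good to 2 percentage points, and zeta's reading at 80.0 min stands above the one at 60.0 min. It is a rough figure.

Your figure for now? The last reading, 35%.

And Friday's? The wait is 1.09 half-lives, so I say 16.4%.

Tuesday's? Delta gives 325 min, longer than zeta's by a factor 1.48. Two such steps up make the wait 2.39 half-lives, so Tuesday's loses more than Friday's.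

But Monday's might win links back? Then, on my half-life, they must reach 74.7% just after the removal to return to 35%. That is above every reading in either run. Even a rise to the highest reading, 52%, ends at 24.4%. So I answer none.

The forecast gave 35.5% now, 32% after Friday's and 47% after Monday's, and chose Monday's where I chose none: “Monday's is therefore best, though this rests on the assumed reversibility.”

The flask gives 34.6% now, and the best option is none.

    first end groups + protic impurity → quenched substrate (k = 0.228 M⁻¹ s⁻¹, Ea = 41.0 kJ mol⁻¹)
    first end groups + links → side product (k = 9.02 × 10⁻⁵ M⁻¹ s⁻¹, Ea = 92.0 kJ mol⁻¹)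
    first end groups + second end groups ⇌ links + by-product (K = 1.72, k = 0.0374 M⁻¹ s⁻¹, Ea = 65.0 kJ mol⁻¹, ΔH = −12.0 kJ mol⁻¹)
    (constants at 60 °C)

Friday's ended at 20.4%, which is 0.762 half-lives where I counted 1.09. Monday's ended at 32.5%, which is 2 points below 34.6%. Now take the neighbouring flask, the same charge at 35 °C. Stepping the factor 1.48 down from 60 °C gives a half-life of 1550 min, so 2.0 h is 0.0773 half-lives. Counted from delta's highest reading, 52%, links should then stay near 49.3%. That flask held links at 55.9% after 120 min, with side product at 3.62% of the first end groups charged.

(The numbers in the tables come from a simulation with made-up constants; the scatter is artificial.)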